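(Readings and results are calculated on assumed constants, noise included.)

The summer flask differs from the dawn flask in one charge, 0.400 M of target put in at the start, so I asked what that target does in 50 min.

| flask | starting material | partner | catalyst | target | time |
|---|---|---|---|---|---|
| dawn | 0.500 M | 1.50 M | 0.00100 M |  |  |
| autumn | 0.200 M | 1.20 M | 0.00100 M |  |  |
| winter | 0.750 M | 1.50 M | 0.00100 M |  |  |
| midnight | 0.500 M | 2.20 M | 0.00100 M |  |  |
| summer | 0.500 M | 1.50 M | 0.00100 M | 0.400 M | 50 min |

- dawn run (time / min: [target] / M): 2.2: 0.013; 6.7: 0.053; 13: 0.088; 20: 0.136; 29: 0.166; 39: 0.193; 50: 0.205
- autumn run (time / min: [target] / M): 2.2: 0.012; 6.7: 0.036; 13: 0.063; 20: 0.083; 29: 0.085; 39: 0.103; 50: 0.108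
- winter run (time / min: [target] / M): 2.2: 0.018; 6.7: 0.079; 13: 0.126; 20: 0.166; 29: 0.217; 39: 0.250; 50: 0.267
- midnight run (time / min: [target] / M): 2.2: 0.029; 6.7: 0.058; 13: 0.108; 20: 0.132; 29: 0.178; 39: 0.204; 50: 0.226

(scatter of a reading: 0.005 M)

- the power of [partner] that the first rate follows, about the charge of the dawn run; measure it at two percent of starting material made into target
- the power of [starting material] that the first rate follows, about the charge of the dawn run; measure it at two percent of starting material made into target (one fixed amount of target, the same in the runs compared)
- target in the summer run at 50 min, as a share of the starting material charged

- Overall: starting material + partner -> target, with catalyst as catalyst.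
- Constant volume, constant temperature.
- The analysis sees a species whether free or bound.
- "The second partner" is partner.
- An order is taken over about fifteen percent of the charge, up and down.
- A share of target counts the target that was charged too.

I began from above. If charged target simply stayed and the making went on as in dawn, summer would hold the charge plus dawn's 0.205 M, which is 121% of the starting material.

For the bound from below I supposed that the slowing was target being lost, and I let a loss constant stand for the fraction of the target present that vanishes per minute. A first-order loss treats charged and made target alike, so the two parts add, and the amount lost by a given time is that constant times the area under the target curve. In the autumn run this area up to 50 min came to 228 M·s. Target made there cannot exceed the 0.200 M of starting material, the limiting reagent, so on these scattered readings the constant stood at or below about 0.0242 min⁻¹. With dawn's making unchanged, that estimate put summer at about 64.8% or above.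

To tighten this I read the orders. Winter against autumn at 13 min, two runs that differ in partner as well, gave 0.524 as a rough reading in starting material, near a half. Midnight against dawn, summing the readings at 13 min and 20 min, gave 0.180 in partner, which I neglected. Half-order making from autumn's early rate of 0.00485 M min⁻¹ gave 0.169 M made by 50 min. Of this, 0.108 M was read, so my loss constant was 0.0160 min⁻¹, and I committed to 76.9%.

The forecast gave 118%, inside my bracket, with orders 0.4 in partner and 0.6 in starting material, and it read the slowing as “time-based catalyst decay”.

The flask gave 72.9%, which is 4 percentage points below my figure, with orders 0.14 in partner and 0.55 in starting material.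

    catalyst + starting material ⇌ catalyst-substrate complex (168.6 M⁻¹ min⁻¹, 90.60 min⁻¹)
    catalyst-substrate complex + partner → target + catalyst (438.6 M⁻¹ min⁻¹)
    2 starting material ⇌ idle substrate dimer, settled at all times (59.30 M⁻¹)
    target → decomposed product (0.01878 min⁻¹)

In these equations target goes to decomposed product with a half-life of 36.9 min. Put to the winter run, where the area under the curve is 528 M·s, my loss constant counts 0.141 M of target gone by 50 min, about half of the 0.267 M still read there.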